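Slowness can hide inside scatter, and that is the dispute over the red flask, in which J (substrate) and G (reagent) give Q over the catalyst Z.

| setting | ochre | teal | violet | red |
|---|---|---|---|---|
| J | 0.300 M | 0.120 M | 0.300 M | 0.300 M |
| G | 0.300 M | 0.120 M | 0.300 M | 0.300 M |
| Z | 0.0150 M | 0.0150 M | 0.0220 M | 0.0150 M |
| time |  |  |  | 250 min |

- ochre run (time / min: [Q] / M): 8.9: 0.093; 18: 0.111; 27: 0.111; 35: 0.112; 44: 0.111; 53: 0.106; 62: 0.108
- teal run (time / min: [Q] / M): 8.9: 0.042; 18: 0.050; 27: 0.054; 35: 0.056; 44: 0.062; 53: 0.058; 62: 0.056
- violet run (time / min: [Q] / M): 8.9: 0.115; 18: 0.121; 27: 0.127; 35: 0.121; 44: 0.124; 53: 0.131; 62: 0.124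

(standard deviation of a reading: 0.004 M)

- Overall: J + G -> Q, with Z as catalyst.
- Constant volume, constant temperature.
- "The second partner" is G.
- An order is taken over about fifteen percent of the charge, up and down.

- reaction order in [Z] at the outset, round the charge of the ochre run, defined at two percent of the J turned into Q
- Q in the red run at 250 min, as a share of the J charged

Two chemists read these runs, and both reject equilibrium. The violet flask, with more Z at the same J and G, levels higher, at 0.125 M against 0.110 M in the ochre flask, and a catalyst cannot move an end state.

The first chemist says the ochre flask has stalled as its catalyst lost activity. The red flask has the same charge, so she carries over the mean ochre reading from 27 min on, divided by the J charged: 36.5%, the stall share.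

The second chemist says the flask is merely slow. Two readings differ by chance with a standard deviation of 1.4 times the scatter, so a rise of twice that between 18 min and 62 min goes unseen in the ochre flask. That is a creep of 2.57 × 10⁻⁴ M min⁻¹. Run on to 250 min, it gives 52.6%, more than the stall share.

The measured ochre change between those two times, −0.00300 M, lies within the chance spread of 0.00566 M, so its sign tells neither side anything. I take the first side on other grounds: the ochre flask made Q at 0.0104 M min⁻¹ on average up to 8.9 min, about 40.6 times the creep, whereas if J and G went into Q, the product of their concentrations has fallen to only 40.3% of its start. For the order in Z, the first violet and ochre readings give 0.554, but both flasks have already slowed by 8.9 min, so I expect nearer 1 at the outset.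

The forecast, 37.5% and an order of 0.9, stands a little above my share and rests on the view that “The late slopes are flat within noise”.

The simulation gives 37.6% and an order of 0.96.

    Z + J → Dz + L (11.58 M⁻¹ min⁻¹)
    Dz + G → Q + Z (70.80 M⁻¹ min⁻¹)
    2 Z → 2 Zu (20.34 M⁻¹ min⁻¹)
    Q + G → E (0.1962 M⁻¹ min⁻¹)

The red flask ends 1 percentage point above the stall share and 15 points below the creep estimate. Its level stands so low because of the step from 2 Z to 2 Zu acting together with the step from Q + G to E. Without the step from Z to Zu, Q in the red run at 250 min stands at 77.6%, and without the step to E it stands at 79.1%.

Readings and results are calculated for substances that don't exist; the scatter is artificial.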